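(The runs are simulated with constants of no real substance.)

Read the balance first. This note is for whoever takes over the bench, and I count everything as fractions of the substrate charged.

all flasks: substrate 0.074 M

| charge | reagent | remark | time |
|---|---|---|---|
| summer | 1 equiv | run made earlier |  |
| midnight | 1.5 equiv | run made earlier |  |
| flask | 2.00 equiv |  | 15 min |

| run | time / min | single product / % | double product / % |
|---|---|---|---|
| summer | 2.50 | 41.2 | 25.2 |
| summer | 5.00 | 40.9 | 25.8 |
| summer | 6.00 | 42.3 | 24.9 |
| summer | 10.0 | 40.5 | 25.0 |
| midnight | 0.667 | 32.8 | 48.3 |
| midnight | 1.50 | 31.3 | 47.7 |
| midnight | 4.00 | 31.8 | 47.2 |
| midnight | 10.0 | 31.3 | 46.6 |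

(readings scatter by 1 percentage point)

- the earlier runs were read with a standard deviation of 1 percentage point
- a reading or a percentage of double product counts all its forms, free or not

- equivalents of reagent to substrate, everything else as given, that leave most single product at 15 min
- the amount of single product then, in percent of the substrate charged
- the amount of single product with the amounts as given

The readings of both earlier runs stand level from the first point, so I leave the clock alone and look at the reagent. I count one reagent per single product and two per double product, and I call the charge minus these the reagent gap. On the mean readings the gap is 0.0833 in the summer run and 0.233 in the midnight run. Carried on in a straight line to the 2.00 equiv of this flask, my reckoning gives a gap of 0.383. So some reagent goes where I cannot read it, but the gap alone gives me no single product. The forecast does give it: 17 % in this flask, and 42 % at 0.9 equiv, on the view that “each run finishes within a minute”.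

    crystals ⇌ double product, rate k1*(cs1 - [double product]) while solid is left; crystals form when [double product] > cs1 (solubility = 1.30 mM, k = 0.514 /s)
    reagent + single product → double product + by-product (k = 2.88 /M/s)
    substrate + reagent → single product + by-product (k = 3.68 /M/s)
    reagent + double product → triple product + by-product (k = 2.17 /M/s)
    reagent + triple product → tetra adduct + by-product (k = 0.226 /M/s)

This flask gives 12.9 % of single product, and the best is 41.4 % at 0.964 equiv, as the forecast said within its margins. Its reagent stands at 0 %, so reagent is the limiting reagent, and waiting changes nothing. Its gap is 0.478 against my 0.383, and triple product at 3 reagents with tetra adduct at 4 comes to 0.478. The neighbour with 0.30 M of substrate has the same equivalents, but my line came from runs at 0.074 M, so my 0.383 does not carry over to it. Its gap is 0.754, the same count gives 0.754, and it holds 18.6 % of single product.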